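(The data are calculated for substances that don't exist; noise was put on by code.)

I have one more run to charge, so the question is which charge of starting material leaves the highest [target] when the flask is stopped. Reagent is fed in over 1.5 min, and the stop comes at 2.5 min.

| flask | starting material | reagent | remark | time |
|---|---|---|---|---|
| green | 15 mM | 16 mM (fed, over 1.5 min) | run made earlier; the fed solution adds 0.10 times the starting volume |  |
| red | 110 mM | 16 mM (fed, over 1.5 min) | run made earlier; the fed solution adds 0.10 times the starting volume |  |
| maple | 10 mM | 16.0 mM (fed, over 1.5 min) | the fed solution adds 0.10 times the starting volume | 2.5 min |
| cedar | 20 mM | 16.0 mM (fed, over 1.5 min) | the fed solution adds 0.10 times the starting volume | 2.5 min |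
| larch | 40 mM | 16.0 mM (fed, over 1.5 min) | the fed solution adds 0.10 times the starting volume | 2.5 min |
| elm | 80 mM | 16.0 mM (fed, over 1.5 min) | the fed solution adds 0.10 times the starting volume | 2.5 min |

| run | time / s | target / % | starting material / % |
|---|---|---|---|
| green | 10.0 | 0.6 | 98.4 |
| green | 15.0 | 0.5 | 98.0 |
| green | 25.0 | 1.5 | 96.4 |
| green | 40.0 | 3.6 | 91.3 |
| green | 60.0 | 5.3 | 82.7 |
| green | 120 | 10.4 | 55.3 |
| red | 10.0 | 0 | 99.1 |
| red | 15.0 | 0.7 | 99.8 |
| red | 25.0 | 0.8 | 98.2 |
| red | 40.0 | 1.9 | 96.0 |
| red | 60.0 | 2.7 | 92.2 |
| red | 120 | 2.9 | 85.5 |

(each reading ± 0.5 percentage points)

- every charge counts on the volume at the start, and the solution that is fed holds the whole dose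
- steps under discussion: starting material + reagent -> intermediate A; starting material + reagent -> target; intermediate A <-> intermediate B; reagent + intermediate B <-> intermediate C; target -> over-reaction product
- "hardly changes" means that all values lie within two and a half points (for a concentration: within two and a half percent of the largest)

- [target] at the end for maple, cedar, larch, elm, in this order
- how that number moves from the first to the last of them (falls all the way / falls, then rises / rises, then falls / hardly changes / rises all the way)

My choice hangs on how long target survives once made, since it passes on to over-reaction product, and the red run lets me read that. Between 60.0 s and 120 s red target goes from 2.7% to 2.9%, standing near 2.80%, while starting material falls by 6.7 percentage points. If target stands still, its making and its loss balance. The green reading at 40.0 s gives the selectivity, the share of consumed starting material that appears as target, as 0.414. So red makes 2.8 points of target in that interval and must lose as much, which gives the target's half-life, the time in which its stock halves with no new making, of 42.0 s. This is a reading, rough at a scatter of 0.5 points on each point.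

From the end of the feed to the stop are 60.0 s, longer than that half-life: 1.43 half-lives, so 37.2% of the target standing at the end of the feed survives. The target made late therefore counts, and a flask must still be working then. By 120 s red has consumed 16.0 mM of starting material against 16 mM of reagent charged, whereas green has consumed 6.71 mM, which is too little. I want a charge between them.

The forecast gives 1.05 mM, 1.7 mM, 2.2 mM and 2.1 mM, so rises, then falls, on the grounds that “Dilute runs convert too little; concentrated runs form target early, which then has time to decay.” I charge larch.

    starting material + reagent → intermediate A (k = 0.435 /M/s)
    starting material + reagent → target (k = 0.327 /M/s)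
    intermediate A ⇌ intermediate B (K = 0.956, k = 0.0141 /s)
    reagent + intermediate B ⇌ intermediate C (K = 100 /M, k = 0.523 /M/s)
    target → over-reaction product (k = 0.0158 /s)

The flasks give 0.896 mM, 1.45 mM, 1.84 mM and 1.74 mM, so the shape is rises, then falls, with larch above the others. The half-life of target in maple, 0.73 min, is short against the 2.5 min of the run. Over the 60.0 s from the end of the feed to the stop, longer than my read half-life of 42.0 s, the last step of the scheme leaves 38.8% of the target that stood, so the 3.84% of target standing in elm at the end of the feed shrinks to 1.49%, and 0.91 points of the final 2.40% came later. In maple the 9.22% shrinks to 3.58%, so 6.3 points of the final 9.86% came later.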